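I want to know how much of the gamma charge has turned into target at the end of its run, and what the rate at the outset answers to when substrate or free catalyst is changed.

| setting | beta | alpha | theta | gamma |
|---|---|---|---|---|
| substrate | 0.600 M | 0.900 M | 0.600 M | 0.240 M |
| free catalyst | 0.0600 M | 0.0600 M | 0.0900 M | 0.0600 M |
| time |  |  |  | 11 h |

| run | time / h | [target] / M |
|---|---|---|
| beta run | 0.84 | 0.0150 |
| beta run | 2.5 | 0.0469 |
| beta run | 4.9 | 0.1275 |
| beta run | 7.7 | 0.2386 |
| beta run | 11 | 0.3602 |
| alpha run | 0.84 | 0.0222 |
| alpha run | 2.5 | 0.0901 |
| alpha run | 4.9 | 0.2610 |
| alpha run | 7.7 | 0.5146 |
| alpha run | 11 | 0.6891 |
| theta run | 0.84 | 0.0190 |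
| theta run | 2.5 | 0.0601 |
| theta run | 4.9 | 0.1497 |
| theta run | 7.7 | 0.2701 |
| theta run | 11 | 0.3841 |

(scatter of a reading: 0.002 M)

- reaction order in [substrate] at the outset, round the charge of the beta run, defined at two percent of the substrate turned into target (one fixed amount of target, the same in the runs compared)
- reaction order in [free catalyst] at the outset, round the charge of the beta run, defined at two percent of the substrate turned into target
- target in the gamma run at 11 h, as a share of the substrate charged

- Overall: substrate -> target, with free catalyst as catalyst.
- Constant volume, constant temperature.
- An order is taken over about fifteen percent of the charge, up and down.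

I follow the beta run in slow motion, writing target as a share of the substrate charged, taking the substrate left as the charge less target, and dividing each interval's rate by the mean substrate left to get a specific rate. In the first instants, between 0.84 h and 2.5 h, target stands near 5.16% and the specific rate reads 0.0338 h⁻¹. In the middle, between 4.9 h and 7.7 h, target stands near 30.5% and the specific rate has grown to 0.0952 h⁻¹, so target is feeding its own formation, which is autocatalysis. A straight line through these two points starts at 0.0213 h⁻¹ at zero target and gives 8.79% of the beta charge as the crossover share, the share of the charge at which target adds as much to the specific rate as the start-up term gives. Towards the end of the beta run, the turnover per hour reads 0.0614 h⁻¹ against 0.0661 h⁻¹ in the interval before.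

The mark of 2 percent lies below the crossover share. The first readings, taken near that mark, give an order in substrate of 0.967 from alpha against beta, and an order in free catalyst of 0.583 from theta against beta, the latter a loose reading with a scatter of about 0.419.

In the gamma run, the same crossover amount of target makes up 22.0% of the smaller charge, a larger share than the 8.79% of the beta charge. Letting the specific rate rise in a straight line from 0.0213 h⁻¹ to twice that value at this share, I integrate to 11 h and reckon 32.5% of the gamma charge as target.

The forecast gives 1.05, 0.58 and 37%, calling the reaction “first order in substrate at fixed target”, and its substrate order and gamma share stand above mine.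

The simulation gives 1.0, 0.43 and 33.5%.

    2 free catalyst ⇌ catalyst dimer, settled at all times (1100 L mol⁻¹)
    free catalyst + substrate → target + free catalyst (4.968 L mol⁻¹ h⁻¹)
    target → decomposed product (0.02610 h⁻¹)
    substrate + target → 2 target (0.4860 L mol⁻¹ h⁻¹)

The 33.5% of the gamma run lies above the crossover share of 22.0%, so late in the gamma run target adds more to the specific rate than the start-up term gives. The simulated gamma run without the conversion of substrate and target into more target shows what that step is worth: due to that conversion, the gamma run reaches 33.5% at the asked time and not 20.6%, a difference of 13 percentage points.

The readings come from a simulation for substances that don't exist.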